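**Retrosynthetic overview**
1. The target comes from its acetonide/benzyl-protected tetralone by one Lewis-acid deprotection; that tetralone comes from an all-cis 1-hydroxy-2-carboxylate by alcohol oxidation and Krapcho loss of the ester.
2. Key disconnection: C1–C2 and C3–C4 of the tetralone ring, a [4+2] between the photoenol of a 2-(naphthylmethyl)benzaldehyde and methyl acrylate on a chiral titanium TADDOLate; the CO2Me group is discarded afterwards.
3. The aldehyde is cut at the aryl–CH2 bond: Negishi coupling of a (4-benzyloxy-8-methoxy-1-naphthyl)methylzinc chloride (from 5-methoxy-1-naphthol) with 5-bromo-2,2-dimethyl-1,3-benzodioxole-4-carbaldehyde (from 4-bromocatechol).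
4. Ring order: the naphthalene and the catechol benzene ring are bought; the dioxole (protecting ring) is closed first; the cyclohexanone ring of the tetralone is the only skeletal ring made, in the key step.
5. Feature: the single stereocentre, tetralone C4, is a doubly benzylic C–H on C4a, ortho to C8a, which carries the C1 carbonyl and has the C8 oxygen on its other side; C1–C8a–C4a–C4 is therefore the hydroxy-ortho-quinodimethane of an ortho-(arylmethyl)benzaldehyde, and C2–C3 is a two-carbon dienophile.

Key step: step 8

Assumption: the sense of induction of the titanium TADDOLate with this dienol is not established; the enantiomer of TADDOL (both are commercial) that gives the S configuration at C4 in a pilot run is used in step 8. Tetralone locants (C1–C8a) are used for the later compounds.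

Step 1
Reactants: 1 4-bromocatechol (4-bromobenzene-1,2-diol)
Product: 2 5-bromo-2,2-dimethyl-1,3-benzodioxole
Conditions: 2,2-dimethoxypropane, TsOH·H2O (cat.), toluene, reflux, MeOH distilled off
Reagents that add atoms: 2,2-dimethoxypropane, COC(C)(C)OC
Why: Acid-catalysed transketalisation (acetonide formation) closes the five-membered dioxole on the ortho-diol and is driven by removal of methanol, while the C–Br bond is inert.

Step 2
Reactants: 2 5-bromo-2,2-dimethyl-1,3-benzodioxole
Product: 4 5-bromo-2,2-dimethyl-1,3-benzodioxole-4-carbaldehyde, via (5-bromo-2,2-dimethyl-1,3-benzodioxol-4-yl)lithium 3 (not isolated)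
Conditions: LiN(iPr)2 (LDA), THF, −78 °C; DMF, −78 to −20 °C; aq NH4Cl
Reagents that add atoms: N,N-dimethylformamide, CN(C)C=O
Why: Directed ortho-lithiation removes the most acidic ring proton, the one at C4 between the dioxole oxygen and bromine, and formylation with DMF follows; at −78 °C the amide base does not exchange bromine and the ortho-bromo aryllithium does not collapse to an aryne.

Step 3
Reactants: 5 5-methoxynaphthalen-1-ol
Product: 6 4-bromo-5-methoxynaphthalen-1-ol
Conditions: NBS (1.0 equiv), MeCN, −20 to 0 °C, dark
Reagents that add atoms: N-bromosuccinimide, O=C1CCC(=O)N1Br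
Why: Electrophilic aromatic bromination is steered by the free hydroxyl, the strongest donor, to its para position C4 (an α-position of the naphthalene), which is why bromination is done before the naphthol is protected and becomes indistinguishable from the methyl ether.

Step 4
Reactants: 6 4-bromo-5-methoxynaphthalen-1-ol
Product: 7 1-(benzyloxy)-4-bromo-5-methoxynaphthalene
Conditions: BnBr, K2CO3, DMF, 25 °C
Reagents that add atoms: benzyl bromide, BrCc1ccccc1
Why: Williamson ether synthesis on the naphtholate, which gives a protecting group that survives organolithium, organozinc, photochemical and Krapcho conditions and leaves with BCl3 at the end.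

Step 5
Reactants: 7 1-(benzyloxy)-4-bromo-5-methoxynaphthalene
Product: 10 [4-(benzyloxy)-8-methoxynaphthalen-1-yl]methanol, via [4-(benzyloxy)-8-methoxynaphthalen-1-yl]lithium 8 (not isolated), via 4-(benzyloxy)-8-methoxynaphthalene-1-carbaldehyde 9 (not isolated)
Conditions: n-BuLi (1.05 equiv), THF, −78 °C; DMF, −78 to 0 °C; then MeOH, NaBH4, 0 °C; aq NH4Cl
Reagents that add atoms: N,N-dimethylformamide, CN(C)C=O
Why: Bromine–lithium exchange at −78 °C is much faster than deprotonation of the benzyl ether, the aryllithium is formylated by DMF, and the aldehyde released in methanol is reduced in the same pot by borohydride.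

Step 6
Reactants: 10 [4-(benzyloxy)-8-methoxynaphthalen-1-yl]methanol
Product: 11 1-(benzyloxy)-4-(chloromethyl)-5-methoxynaphthalene
Conditions: SOCl2 (1.2 equiv), CH2Cl2, 0 °C; evaporated cold and used at once
Reagents that add atoms: thionyl chloride, ClS(Cl)=O
Why: Deoxychlorination through the chlorosulfite is fast for this electron-rich benzylic alcohol, and the labile chloride is not stored or chromatographed.

Step 7
Reactants: 11 1-(benzyloxy)-4-(chloromethyl)-5-methoxynaphthalene, 4 5-bromo-2,2-dimethyl-1,3-benzodioxole-4-carbaldehyde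
Product: 13 5-{[4-(benzyloxy)-8-methoxynaphthalen-1-yl]methyl}-2,2-dimethyl-1,3-benzodioxole-4-carbaldehyde, via {[4-(benzyloxy)-8-methoxynaphthalen-1-yl]methyl}zinc chloride 12 (not isolated)
Conditions: activated Zn dust, LiCl, THF, 0 to 25 °C; then added slowly to 4, Pd(OAc)2 (2 mol%), SPhos (4 mol%), THF, 25 °C
Reagents that add atoms: none
Why: LiCl-assisted zinc insertion gives the benzylic zinc chloride and Negishi cross-coupling follows, because oxidative addition of zerovalent palladium into the C–Br bond ortho to the formyl group and transmetalation should be faster at 25 °C than uncatalysed addition of the zinc reagent to the doubly ortho-substituted aldehyde.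

Step 8
Reactants: 13 5-{[4-(benzyloxy)-8-methoxynaphthalen-1-yl]methyl}-2,2-dimethyl-1,3-benzodioxole-4-carbaldehyde, 14 methyl acrylate
Product: 16 methyl (1S,2S,4S)-4-[4-(benzyloxy)-8-methoxynaphthalen-1-yl]-1-hydroxy-7,8-(isopropylidenedioxy)-1,2,3,4-tetrahydronaphthalene-2-carboxylate (all-cis), via (Z)-hydroxy-ortho-quinodimethane 15 (not isolated)
Conditions: Ti(OiPr)4 (1.5 equiv), TADDOL (1.5 equiv, recovered) of the enantiomeric series that gives 16, 14 (5 equiv), degassed toluene, hν 365 nm (LED), 0 °C; aq NaHCO3
Reagents that add atoms: none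
Why: Proposed new method: light of 365 nm excites only the aryl aldehyde, whose n,π* state takes a hydrogen from the doubly benzylic CH2 by 1,5-transfer and relaxes to the (Z)-dienol 15 with OH and naphthyl both outward; the dienol oxygen displaces isopropoxide on the titanium TADDOLate, which also binds the acrylate carbonyl, and a concerted endo [4+2] cycloaddition restores the benzene ring. The closest known reaction type is the Ti(OiPr)4/TADDOL-mediated photoenolisation/Diels–Alder reaction of 2-methylbenzaldehydes with enone dienophiles; untested here are the aryl-bearing diene terminus, which makes C4 stereogenic, the simple acrylate, and the naphthalene chromophore in the same molecule. The one ring closed, the six-membered carbocycle C1–C2–C3–C4–C4a–C8a, forms by a suprafacial intermolecular [4+2] cycloaddition that makes C1–C2 and C3–C4 together. C4 is fixed by the outward geometry of the naphthylmethylidene terminus together with the diene face left open by the TADDOLate, C1 by the (Z)-enol geometry on that same face, and C2 by the endo position of the ester held by the titanium bridge, so OH, CO2Me and naphthyl end up all cis. The step needs ortho regiochemistry (ester next to the carbinol), which the titanium tether and the larger HOMO coefficient at the aryl-substituted terminus both favour, and it needs hydrogen transfer to outrun energy transfer to the naphthalene, for which the substrate offers a weak diarylmethane C–H held next to the carbonyl and an aldehyde absorption beyond the naphthalene edge.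

Step 9
Reactants: 16 methyl (1S,2S,4S)-4-[4-(benzyloxy)-8-methoxynaphthalen-1-yl]-1-hydroxy-7,8-(isopropylidenedioxy)-1,2,3,4-tetrahydronaphthalene-2-carboxylate
Product: 17 methyl (4S)-4-[4-(benzyloxy)-8-methoxynaphthalen-1-yl]-7,8-(isopropylidenedioxy)-1-oxo-1,2,3,4-tetrahydronaphthalene-2-carboxylate (C2 epimers and enol form)
Conditions: Dess–Martin periodinane (1.3 equiv), NaHCO3, CH2Cl2, 0 to 25 °C
Reagents that add atoms: none
Why: Dess–Martin oxidation of the benzylic secondary alcohol under buffered, non-basic conditions gives the β-keto ester without dehydration; the C1 and C2 stereocentres are erased on purpose and C4 is not involved.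

Step 10
Reactants: 17 methyl (4S)-4-[4-(benzyloxy)-8-methoxynaphthalen-1-yl]-7,8-(isopropylidenedioxy)-1-oxo-1,2,3,4-tetrahydronaphthalene-2-carboxylate
Product: 18 (4S)-4-[4-(benzyloxy)-8-methoxynaphthalen-1-yl]-7,8-(isopropylidenedioxy)-3,4-dihydronaphthalen-1(2H)-one
Conditions: LiCl (3 equiv), H2O (2 equiv), DMSO, 130 °C, argon
Reagents that add atoms: none
Why: Krapcho dealkoxycarbonylation (chloride attack on the ester methyl group, then loss of CO2 from the β-keto carboxylate) runs near neutrality, so the C4–H, which is acidified only through the arene, should not epimerise and the acetonide and benzyl ether are untouched.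

Step 11
Reactants: 18 (4S)-4-[4-(benzyloxy)-8-methoxynaphthalen-1-yl]-7,8-(isopropylidenedioxy)-3,4-dihydronaphthalen-1(2H)-one
Product: 19 (4S)-7,8-dihydroxy-4-(4-hydroxy-8-methoxynaphthalen-1-yl)-3,4-dihydronaphthalen-1(2H)-one (CNP0535815.1)
Conditions: BCl3 (1 M in CH2Cl2, 6 equiv), pentamethylbenzene (3 equiv), CH2Cl2, −78 to 0 °C; then aq NaHCO3
Reagents that add atoms: none
Why: Lewis-acid ether cleavage with BCl3 removes the aryl benzyl ether (benzyl cation trapped by pentamethylbenzene) and, helped by chelation to the C1 carbonyl, the catechol acetonide, while the unchelated naphthyl methyl ether should survive at or below 0 °C and the acidic medium leaves C4 untouched.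

**Compound list**
1 | 4-bromocatechol | Oc1ccc(Br)cc1O | starting material
2 | 5-bromo-2,2-dimethyl-1,3-benzodioxole | CC1(C)Oc2ccc(Br)cc2O1 | intermediate
3 | (5-bromo-2,2-dimethyl-1,3-benzodioxol-4-yl)lithium | [Li]c1c(Br)ccc2OC(C)(C)Oc12 | intermediate
4 | 5-bromo-2,2-dimethyl-1,3-benzodioxole-4-carbaldehyde | O=Cc1c(Br)ccc2OC(C)(C)Oc12 | intermediate
5 | 5-methoxynaphthalen-1-ol | COc1cccc2c(O)cccc12 | starting material
6 | 4-bromo-5-methoxynaphthalen-1-ol | COc1cccc2c(O)ccc(Br)c12 | intermediate
7 | 1-(benzyloxy)-4-bromo-5-methoxynaphthalene | COc1cccc2c(OCc3ccccc3)ccc(Br)c12 | intermediate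
8 | [4-(benzyloxy)-8-methoxynaphthalen-1-yl]lithium | [Li]c1ccc(OCc2ccccc2)c2cccc(OC)c12 | intermediate
9 | 4-(benzyloxy)-8-methoxynaphthalene-1-carbaldehyde | O=Cc1ccc(OCc2ccccc2)c2cccc(OC)c12 | intermediate
10 | [4-(benzyloxy)-8-methoxynaphthalen-1-yl]methanol | OCc1ccc(OCc2ccccc2)c2cccc(OC)c12 | intermediate
11 | 1-(benzyloxy)-4-(chloromethyl)-5-methoxynaphthalene | ClCc1ccc(OCc2ccccc2)c2cccc(OC)c12 | intermediate
12 | {[4-(benzyloxy)-8-methoxynaphthalen-1-yl]methyl}zinc chloride | Cl[Zn]Cc1ccc(OCc2ccccc2)c2cccc(OC)c12 | intermediate
13 | 5-{[4-(benzyloxy)-8-methoxynaphthalen-1-yl]methyl}-2,2-dimethyl-1,3-benzodioxole-4-carbaldehyde | O=Cc1c(Cc2ccc(OCc3ccccc3)c3cccc(OC)c23)ccc2OC(C)(C)Oc12 | intermediate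
14 | methyl acrylate | C=CC(=O)OC | starting material
15 | (Z)-hydroxy-ortho-quinodimethane (photoenol of 13, OH and naphthyl outward) | O/C=C1/C(=C/c2ccc(OCc3ccccc3)c3cccc(OC)c23)C=CC2=C1OC(C)(C)O2 | intermediate
16 | methyl (1S,2S,4S)-4-[4-(benzyloxy)-8-methoxynaphthalen-1-yl]-1-hydroxy-7,8-(isopropylidenedioxy)-1,2,3,4-tetrahydronaphthalene-2-carboxylate | COC(=O)[C@H]1C[C@@H](c2ccc(OCc3ccccc3)c3cccc(OC)c23)c2ccc3OC(C)(C)Oc3c2[C@H]1O | intermediate
17 | methyl (4S)-4-[4-(benzyloxy)-8-methoxynaphthalen-1-yl]-7,8-(isopropylidenedioxy)-1-oxo-1,2,3,4-tetrahydronaphthalene-2-carboxylate | COC(=O)C1C[C@@H](c2ccc(OCc3ccccc3)c3cccc(OC)c23)c2ccc3OC(C)(C)Oc3c2C1=O | intermediate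
18 | (4S)-4-[4-(benzyloxy)-8-methoxynaphthalen-1-yl]-7,8-(isopropylidenedioxy)-3,4-dihydronaphthalen-1(2H)-one | COc1cccc2c(OCc3ccccc3)ccc([C@@H]4CCC(=O)c5c4ccc4OC(C)(C)Oc54)c12 | intermediate
19 | (4S)-7,8-dihydroxy-4-(4-hydroxy-8-methoxynaphthalen-1-yl)-3,4-dihydronaphthalen-1(2H)-one | COc1cccc2c(O)ccc([C@@H]3CCC(=O)c4c3ccc(O)c4O)c12 | target

**Step count**
Total: 11 steps. Longest linear sequence: 9 steps (steps 3–11, from 5-methoxynaphthalen-1-ol); the benzodioxole branch (steps 1–2) joins at step 7.

**Steps most likely to fail**

Step 8 (Proposed new method). Energy transfer from the excited aldehyde to the naphthalene may outrun hydrogen transfer, so that no dienol forms. The naphthyl group may also turn inward on the diene terminus, or the TADDOLate may discriminate the diene faces poorly, which would erode the configuration at C4. Fallback, from 13 back to 18, forms the same two bonds in the ground state. Pinnick oxidation of 13 (NaClO2, NaH2PO4, 2-methyl-2-butene, t-BuOH/H2O) should give 5-{[4-(benzyloxy)-8-methoxynaphthalen-1-yl]methyl}-2,2-dimethyl-1,3-benzodioxole-4-carboxylic acid F1, and MeI/K2CO3 in DMF its methyl ester F2. LiN(iPr)2 in THF at −78 °C removes a doubly benzylic proton of F2; the diarylmethyl anion adds to methyl acrylate and the resulting ester enolate closes onto the benzoate (Michael/Dieckmann sequence, Staunton–Weinreb-type annulation) to give the racemic β-keto ester F3. Krapcho dealkoxycarbonylation as in step 10 gives the racemic tetralone F4, which is resolved by preparative HPLC on a polysaccharide chiral stationary phase; the (S)-enantiomer is 18 and the (R)-tetralone F5 is set aside.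

Step 7. The benzylic zinc reagent may add to the aldehyde of 4 or of 13, and zinc insertion into the very electron-rich chloride may be accompanied by Wurtz-type homocoupling or by ionisation and self-alkylation of 11. Fallback, from 7 and 4 back to 13, uses boron instead of zinc and needs no benzylic chloride. Aryllithium 8, made from 7 as in step 5, is treated at −78 °C with 2-(chloromethyl)-4,4,5,5-tetramethyl-1,3,2-dioxaborolane and warmed, so that 1,2-aryl migration with loss of chloride (Matteson homologation) gives 2-{[4-(benzyloxy)-8-methoxynaphthalen-1-yl]methyl}-4,4,5,5-tetramethyl-1,3,2-dioxaborolane F6. Suzuki–Miyaura coupling of F6 with 4 (Pd(OAc)2, SPhos, K3PO4, toluene/H2O, 80 °C) should give 13; boronates do not add to aldehydes, and steps 5 and 6 are bypassed.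

Step 3. Regiocontrol may be lost (attack ortho to the hydroxyl, double bromination), or the electron-rich naphthol may be oxidised towards the quinone by the N-bromo reagent. Fallback, from 5 back to 9, installs the carbon directly instead of a halogen. para-Formylation of 5 with triethyl orthoformate and AlCl3 in toluene (0 to 25 °C, then dilute HCl) should give 4-hydroxy-8-methoxynaphthalene-1-carbaldehyde F7; O-benzylation (BnBr, K2CO3, DMF) gives 9, here isolated, and NaBH4 in MeOH takes it to 10 as in the second half of step 5.

**Further compounds**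
F1 | step 8 | 5-{[4-(benzyloxy)-8-methoxynaphthalen-1-yl]methyl}-2,2-dimethyl-1,3-benzodioxole-4-carboxylic acid | OC(=O)c1c(Cc2ccc(OCc3ccccc3)c3cccc(OC)c23)ccc2OC(C)(C)Oc12
F2 | step 8 | methyl 5-{[4-(benzyloxy)-8-methoxynaphthalen-1-yl]methyl}-2,2-dimethyl-1,3-benzodioxole-4-carboxylate | COC(=O)c1c(Cc2ccc(OCc3ccccc3)c3cccc(OC)c23)ccc2OC(C)(C)Oc12
F3 | step 8 | racemic methyl 4-[4-(benzyloxy)-8-methoxynaphthalen-1-yl]-7,8-(isopropylidenedioxy)-1-oxo-1,2,3,4-tetrahydronaphthalene-2-carboxylate | COC(=O)C1CC(c2ccc(OCc3ccccc3)c3cccc(OC)c23)c2ccc3OC(C)(C)Oc3c2C1=O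
F4 | step 8 | racemic 4-[4-(benzyloxy)-8-methoxynaphthalen-1-yl]-7,8-(isopropylidenedioxy)-3,4-dihydronaphthalen-1(2H)-one | COc1cccc2c(OCc3ccccc3)ccc(C4CCC(=O)c5c4ccc4OC(C)(C)Oc54)c12
F5 | step 8 | (4R)-4-[4-(benzyloxy)-8-methoxynaphthalen-1-yl]-7,8-(isopropylidenedioxy)-3,4-dihydronaphthalen-1(2H)-one | COc1cccc2c(OCc3ccccc3)ccc([C@H]4CCC(=O)c5c4ccc4OC(C)(C)Oc54)c12
F6 | step 7 | 2-{[4-(benzyloxy)-8-methoxynaphthalen-1-yl]methyl}-4,4,5,5-tetramethyl-1,3,2-dioxaborolane | CC1(C)OB(Cc2ccc(OCc3ccccc3)c3cccc(OC)c23)OC1(C)C
F7 | step 3 | 4-hydroxy-8-methoxynaphthalene-1-carbaldehyde | O=Cc1ccc(O)c2cccc(OC)c12
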